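The flavanone is traced back to a flavone whose ring C is cut at C8a–O1, C4a–C4 and O1–C2. The feature used is that C8a (bearing O1) and C4a (bearing the C4 carbonyl) are neighbouring ring A carbons, lying between the C8 side chain and the C5 methoxy group. This is the pattern left when a C4a≡C8a aryne takes up a carboxylic acid. A single operation brings in O1, C2, C3, C4 and the whole of ring B from an arylpropiolic acid and closes ring C. The aryne precursor is a 2-silylaryl triflate that already carries the (R)-configured side chain, made by auxiliary-controlled alkylation. C2 is set afterwards by asymmetric conjugate reduction.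

Key step: step 15

Remark (assumption): the sense of induction of the copper hydride catalyst in step 16 is not predicted here; the ligand enantiomer to be used is the one that adds hydride to the Re face of C2, fixed in a pilot run (the two C2 epimers are diastereomers).

Abbreviation: SC = (2R)-5-methyl-2-(prop-1-en-2-yl)-5-(triethylsilyloxy)hexyl. Atom numbers are those of the flavanone (O1, C2–C4, C4a, C5–C8, C8a; ring B primed).

**Side chain (steps 1–6)**

Step 1
Reactants: 1 (4S)-4-benzyl-1,3-oxazolidin-2-one; 2 3-methylbut-2-enoyl chloride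
Product: 3 (4S)-4-benzyl-3-(3-methylbut-2-enoyl)-1,3-oxazolidin-2-one
Conditions: n-BuLi, THF, −78 °C; then 2, −78 to 0 °C
Reagents that add atoms: none
Why: N-acylation of the lithiated oxazolidinone by the acid chloride, the standard way of attaching this auxiliary.

Step 2
Reactants: 3; 4 prenyl bromide (1-bromo-3-methylbut-2-ene)
Product: 5 (4S)-4-benzyl-3-[(2S)-5-methyl-2-(prop-1-en-2-yl)hex-4-enoyl]-1,3-oxazolidin-2-one
Conditions: NaN(SiMe3)2, THF, −78 °C; then 4, −78 to −40 °C
Reagents that add atoms: none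
Why: Deconjugative Evans alkylation: γ-deprotonation gives the chelated sodium dienolate, which the allylic bromide attacks at the α-carbon on the face away from the benzyl group, setting the (2S) centre that becomes, after the change of CIP priorities, the (R) side-chain centre of the target.

Step 3
Reactants: 5
Product: 6 (4S)-4-benzyl-3-{(2S)-2-[(3,3-dimethyloxiran-2-yl)methyl]-3-methylbut-3-enoyl}-1,3-oxazolidin-2-one (both epimers at the oxirane carbon)
Conditions: mCPBA (1.05 equiv), CH2Cl2, 0 °C
Reagents that add atoms: 3-chloroperoxybenzoic acid, O=C(OO)c1cccc(Cl)c1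
Why: Prilezhaev epoxidation is expected to take the electron-rich trisubstituted alkene well ahead of the 1,1-disubstituted isopropenyl group, which sits next to the acyl carbon; the oxirane CH is left as a mixture because it becomes CH2 in step 4.

Step 4
Reactants: 6
Product: 7 (2S)-5-methyl-2-(prop-1-en-2-yl)hexane-1,5-diol
Conditions: LiAlH4, THF, 0 to 50 °C
Reagents that add atoms: none
Why: Hydride reduction cleaves the imide to the primary alcohol (auxiliary released) and opens the trisubstituted epoxide at its less substituted carbon to the tertiary alcohol; the stereocentre is not involved.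

Step 5
Reactants: 7
Product: 8 (5S)-6-iodo-2-methyl-5-(prop-1-en-2-yl)hexan-2-ol
Conditions: I2, PPh3, imidazole, CH2Cl2, 0 °C
Reagents that add atoms: iodine, II
Why: Appel-type iodination (Garegg–Samuelsson conditions) activates only the primary alcohol at 0 °C, and iodide displacement is expected to outrun ether formation by the hindered tertiary hydroxyl.

Step 6
Reactants: 8
Product: 9 triethyl{[(5S)-6-iodo-2-methyl-5-(prop-1-en-2-yl)hexan-2-yl]oxy}silane
Conditions: Et3SiOTf, 2,6-lutidine, CH2Cl2, −78 to 0 °C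
Reagents that add atoms: triethylsilyl trifluoromethanesulfonate, CC[Si](CC)(CC)OS(=O)(=O)C(F)(F)F
Why: Silylation with a silyl triflate is the standard way to cap a tertiary alcohol, and the hindered base leaves the primary iodide alone.

**Ring A aryne precursor (steps 7–12)**

Step 7
Reactants: 10 5-methoxyresorcinol
Product: 11 3-methoxy-5-(methoxymethoxy)phenol
Conditions: MOMCl (1.0 equiv), i-Pr2NEt, THF, 0 °C to rt
Reagents that add atoms: chloromethyl methyl ether, COCCl
Why: O-alkylation with one equivalent gives the mono-ether statistically; the symmetry is broken here, on the cheapest material, so that diol and bis-ether can be separated and recycled and no phenol has to be unmasked by acid later.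

Step 8
Reactants: 11
Product: 12 3-methoxy-5-(methoxymethoxy)phenyl N-(propan-2-yl)carbamate
Conditions: i-PrNCO, Et3N (cat.), CH2Cl2, rt
Reagents that add atoms: isopropyl isocyanate, CC(C)N=C=O
Why: Base-catalysed addition of the phenol to the isocyanate gives the N-monoalkyl carbamate, which directs both metalations and is later cleaved without acid.

Step 9
Reactants: 12
Product: 16 2-iodo-5-methoxy-3-(methoxymethoxy)phenyl N-(propan-2-yl)carbamate, via N-silyl carbamate 13 (not isolated), via aryllithium 14 (not isolated), via N-silyl aryl iodide 15 (not isolated)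
Conditions: t-BuMe2SiOTf (1.05 equiv), TMEDA, Et2O, 0 °C to rt; n-BuLi, TMEDA, −78 °C; I2 in THF, −78 °C to rt; aq. NaHSO4
Reagents that add atoms: iodine, II
Why: Directed ortho-metalation: the silyl triflate is taken up by the N–H (so the MOM acetal is untouched), n-BuLi removes the ring proton flanked by the two strongest directors (carbamate and MOM ether, not methoxy), the aryllithium is iodinated at −78 °C before any anionic Fries shift, and the N–Si bond falls off on work-up.

Step 10
Reactants: 9; 16
Product: 18 5-methoxy-3-(methoxymethoxy)-2-SC-phenyl N-(propan-2-yl)carbamate, via alkylzinc iodide 17 (not isolated)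
Conditions: 9, Zn dust, LiCl, THF, 40 °C; then 16, Pd(OAc)2 (2 mol%), SPhos (4 mol%), THF, rt to 40 °C
Reagents that add atoms: none
Why: Negishi sp3–sp2 coupling: zinc inserts into the primary C–I bond and the SPhos–palladium catalyst is known to join primary alkylzinc halides to hindered, electron-rich aryl iodides, tolerating the carbamate N–H and leaving the β-stereocentre untouched.

Step 11
Reactants: 18
Product: 22 3-methoxy-5-(methoxymethoxy)-6-SC-2-(trimethylsilyl)phenyl N-(propan-2-yl)carbamate, via N-silyl carbamate 19 (not isolated), via aryllithium 20 (not isolated), via N-silyl arylsilane 21 (not isolated)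
Conditions: t-BuMe2SiOTf (1.05 equiv), TMEDA, Et2O, 0 °C to rt; n-BuLi, TMEDA, −78 °C; Me3SiCl, −78 °C to rt; aq. NaHSO4
Reagents that add atoms: chlorotrimethylsilane, C[Si](C)(C)Cl
Why: Second directed ortho-metalation at the only free position ortho to the carbamate, which is also flanked by the methoxy group and therefore preferred over the MOM/methoxy site and over the hindered benzylic CH2; silyl chloride quench.

Step 12
Reactants: 22
Product: 24 3-methoxy-5-(methoxymethoxy)-6-SC-2-(trimethylsilyl)phenyl trifluoromethanesulfonate, via ortho-silyl phenol 23 (not isolated)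
Conditions: DBU, Et2NH, MeCN, 40 °C; then PhNTf2, rt to 40 °C
Reagents that add atoms: N-phenylbis(trifluoromethanesulfonimide), O=S(=O)(N(c1ccccc1)S(=O)(=O)C(F)(F)F)C(F)(F)F
Why: E1cB cleavage of the N-monoalkyl carbamate (the isocyanate is trapped by Et2NH) frees the phenoxide under base only, so the acid-labile aryl C–Si bond survives, and the phenoxide is triflated in the same flask.

**Ring B acid (steps 13–14)**

Step 13
Reactants: 25 4-bromo-3-methoxyphenol
Product: 26 1-bromo-2-methoxy-4-(methoxymethoxy)benzene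
Conditions: MOMCl, i-Pr2NEt, CH2Cl2, 0 °C to rt
Reagents that add atoms: chloromethyl methyl ether, COCCl
Why: Routine O-alkylation of the phenol; the MOM ether withstands fluoride at high temperature.

Step 14
Reactants: 26; 27 propiolic acid
Product: 28 3-[2-methoxy-4-(methoxymethoxy)phenyl]prop-2-ynoic acid
Conditions: Pd(PPh3)2Cl2 (5 mol%), 1,4-bis(diphenylphosphino)butane (10 mol%), DBU, DMSO, 50 °C; then cold aq. citric acid to pH 3
Reagents that add atoms: none
Why: Copper-free Sonogashira-type coupling of the aryl bromide with propiolic acid as its DBU salt, run below the temperature at which arylpropiolates lose CO2.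

**Key step and endgame (steps 15–17)**

Step 15
Reactants: 24; 28
Product: 31 5-methoxy-2-[2-methoxy-4-(methoxymethoxy)phenyl]-7-(methoxymethoxy)-8-SC-4H-chromen-4-one, via aryne 29 (not isolated), via 2-hydroxyaryl ynone 30 (not isolated)
Conditions: 24 (1.0 equiv), 28 (2 equiv), CsF (6 equiv), THF (concentrated), 125 °C, sealed tube
Reagents that add atoms: none
Why: Fluoride attacks silicon and the triflate leaves, giving the C4a≡C8a aryne 29, whose C8a carbon takes up the carboxylate oxygen of 28 (C8a–O1). The C4a aryl anion then adds to the neighbouring ester carbonyl and the four-membered alkoxide opens to the 2-hydroxyaryl ynone 30 (C4a–C4); this is a net insertion of the aryne into the C–O bond of the acid, and the closest known reaction type is exactly this aryne insertion into carboxylic acids, which with arylpropiolic acids ends in flavones. Ring C closes by 6-endo-dig oxa-Michael addition of the C8a phenoxide to the ynone (O1–C2), the proton for C3 coming from the bifluoride formed from the acid. No stereocentre is made, and the side-chain centre is remote from the reacting carbons and is not touched. Two selectivities are needed: the regiochemistry of capture, where the inductive pull of the C5 methoxy group makes C8a the electrophilic aryne carbon and puts the charge on C4a despite the C8 CH2 group, and capture by carboxylate ahead of an intramolecular ene reaction of the aryne with the isopropenyl group, which is favoured by using the cheap acid in excess at high concentration. Closure 6-endo and not 5-exo (aurone) is the usual course of 2-hydroxyaryl ynones under these fluoride conditions.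

Step 16
Reactants: 31
Product: 33 (2S)-5-methoxy-2-[2-methoxy-4-(methoxymethoxy)phenyl]-7-(methoxymethoxy)-8-SC-2,3-dihydro-4H-chromen-4-one, via silyl enol ether 32 (not isolated)
Conditions: Cu(OAc)2 (5 mol%), (R,R)-Ph-BPE (5.5 mol%; see remark), (EtO)2MeSiH, toluene, 0 °C to rt; then aq. NH4F, MeOH, 0 °C
Reagents that add atoms: none
Why: Copper hydride asymmetric conjugate reduction of the chromone C2=C3 bond: the ligand-bound Cu–H delivers hydride to the Re face of C2 (ligand control; the distant side-chain centre has no say) to give the (2S) centre, the product stays as silyl enol ether 32 until the fluoride work-up so that the C4 carbonyl is not reduced, and the isolated alkene is inert in the absence of a proton source.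

Step 17
Reactants: 33
Product: 35 (2S)-7-hydroxy-2-(4-hydroxy-2-methoxyphenyl)-8-[(2R)-5-hydroxy-5-methyl-2-(prop-1-en-2-yl)hexyl]-5-methoxy-2,3-dihydro-4H-chromen-4-one (CNP0288934.1), via bis(trimethylsilyl) ether 34 (not isolated)
Conditions: Me3SiOTf, 2,2′-bipyridyl, MeCN, 0 °C to rt; then Et3N·3HF, rt to 40 °C
Reagents that add atoms: none
Why: Silyl triflate and 2,2′-bipyridyl exchange the two aryl MOM acetals for aryl silyl ethers without protic acid, so the isopropenyl group and the tertiary carbinol cannot ionise or cyclise onto the C7 phenol and C2 is not opened; buffered fluoride then cleaves the two aryl O–Si bonds and the tertiary triethylsilyl ether.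

**Compound list**

1 | (4S)-4-benzyl-1,3-oxazolidin-2-one | O=C1OC[C@H](Cc2ccccc2)N1 | starting material
2 | 3-methylbut-2-enoyl chloride | CC(C)=CC(=O)Cl | starting material
3 | (4S)-4-benzyl-3-(3-methylbut-2-enoyl)-1,3-oxazolidin-2-one | CC(C)=CC(=O)N1[C@@H](Cc2ccccc2)COC1=O | intermediate
4 | prenyl bromide | CC(C)=CCBr | starting material
5 | (4S)-4-benzyl-3-[(2S)-5-methyl-2-(prop-1-en-2-yl)hex-4-enoyl]-1,3-oxazolidin-2-one | C=C(C)[C@H](CC=C(C)C)C(=O)N1[C@@H](Cc2ccccc2)COC1=O | intermediate
6 | (4S)-4-benzyl-3-{(2S)-2-[(3,3-dimethyloxiran-2-yl)methyl]-3-methylbut-3-enoyl}-1,3-oxazolidin-2-one, oxirane epimers | C=C(C)[C@H](CC1OC1(C)C)C(=O)N1[C@@H](Cc2ccccc2)COC1=O | intermediate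
7 | (2S)-5-methyl-2-(prop-1-en-2-yl)hexane-1,5-diol | C=C(C)[C@H](CCC(C)(C)O)CO | intermediate
8 | (5S)-6-iodo-2-methyl-5-(prop-1-en-2-yl)hexan-2-ol | C=C(C)[C@H](CCC(C)(C)O)CI | intermediate
9 | triethyl{[(5S)-6-iodo-2-methyl-5-(prop-1-en-2-yl)hexan-2-yl]oxy}silane | C=C(C)[C@H](CCC(C)(C)O[Si](CC)(CC)CC)CI | intermediate
10 | 5-methoxyresorcinol | COc1cc(O)cc(O)c1 | starting material
11 | 3-methoxy-5-(methoxymethoxy)phenol | COCOc1cc(O)cc(OC)c1 | intermediate
12 | 3-methoxy-5-(methoxymethoxy)phenyl N-(propan-2-yl)carbamate | CC(C)NC(=O)Oc1cc(OC)cc(OCOC)c1 | intermediate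
13 | N-(tert-butyldimethylsilyl) derivative of 12 | CC(C)N(C(=O)Oc1cc(OC)cc(OCOC)c1)[Si](C)(C)C(C)(C)C | intermediate
14 | 2-lithio derivative of 13 (lithium between carbamate and MOM ether) | [Li]c1c(OCOC)cc(OC)cc1OC(=O)N(C(C)C)[Si](C)(C)C(C)(C)C | intermediate
15 | N-(tert-butyldimethylsilyl) derivative of 16 | CC(C)N(C(=O)Oc1cc(OC)cc(OCOC)c1I)[Si](C)(C)C(C)(C)C | intermediate
16 | 2-iodo-5-methoxy-3-(methoxymethoxy)phenyl N-(propan-2-yl)carbamate | CC(C)NC(=O)Oc1cc(OC)cc(OCOC)c1I | intermediate
17 | [(2S)-5-methyl-2-(prop-1-en-2-yl)-5-(triethylsilyloxy)hexyl]zinc iodide | C=C(C)[C@H](CCC(C)(C)O[Si](CC)(CC)CC)C[Zn]I | intermediate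
18 | 5-methoxy-3-(methoxymethoxy)-2-SC-phenyl N-(propan-2-yl)carbamate | C=C(C)[C@H](CCC(C)(C)O[Si](CC)(CC)CC)Cc1c(OCOC)cc(OC)cc1OC(=O)NC(C)C | intermediate
19 | N-(tert-butyldimethylsilyl) derivative of 18 | C=C(C)[C@H](CCC(C)(C)O[Si](CC)(CC)CC)Cc1c(OCOC)cc(OC)cc1OC(=O)N(C(C)C)[Si](C)(C)C(C)(C)C | intermediate
20 | 6-lithio derivative of 19 (lithium between carbamate and methoxy) | C=C(C)[C@H](CCC(C)(C)O[Si](CC)(CC)CC)Cc1c(OCOC)cc(OC)c([Li])c1OC(=O)N(C(C)C)[Si](C)(C)C(C)(C)C | intermediate
21 | N-(tert-butyldimethylsilyl) derivative of 22 | C=C(C)[C@H](CCC(C)(C)O[Si](CC)(CC)CC)Cc1c(OCOC)cc(OC)c([Si](C)(C)C)c1OC(=O)N(C(C)C)[Si](C)(C)C(C)(C)C | intermediate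
22 | 3-methoxy-5-(methoxymethoxy)-6-SC-2-(trimethylsilyl)phenyl N-(propan-2-yl)carbamate | C=C(C)[C@H](CCC(C)(C)O[Si](CC)(CC)CC)Cc1c(OCOC)cc(OC)c([Si](C)(C)C)c1OC(=O)NC(C)C | intermediate
23 | 3-methoxy-5-(methoxymethoxy)-6-SC-2-(trimethylsilyl)phenol | C=C(C)[C@H](CCC(C)(C)O[Si](CC)(CC)CC)Cc1c(OCOC)cc(OC)c([Si](C)(C)C)c1O | intermediate
24 | 3-methoxy-5-(methoxymethoxy)-6-SC-2-(trimethylsilyl)phenyl trifluoromethanesulfonate | C=C(C)[C@H](CCC(C)(C)O[Si](CC)(CC)CC)Cc1c(OCOC)cc(OC)c([Si](C)(C)C)c1OS(=O)(=O)C(F)(F)F | intermediate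
25 | 4-bromo-3-methoxyphenol | Oc1ccc(Br)c(OC)c1 | starting material
26 | 1-bromo-2-methoxy-4-(methoxymethoxy)benzene | COCOc1ccc(Br)c(OC)c1 | intermediate
27 | propiolic acid | C#CC(=O)O | starting material
28 | 3-[2-methoxy-4-(methoxymethoxy)phenyl]prop-2-ynoic acid | COCOc1ccc(C#CC(=O)O)c(OC)c1 | intermediate
29 | 3-methoxy-5-(methoxymethoxy)-6-SC-benzyne (C4a≡C8a aryne) | C=C(C)[C@H](CCC(C)(C)O[Si](CC)(CC)CC)CC1=C(OCOC)C=C(OC)C#C1 | intermediate
30 | 1-[2-hydroxy-6-methoxy-4-(methoxymethoxy)-3-SC-phenyl]-3-[2-methoxy-4-(methoxymethoxy)phenyl]prop-2-yn-1-one | C=C(C)[C@H](CCC(C)(C)O[Si](CC)(CC)CC)Cc1c(OCOC)cc(OC)c(C(=O)C#Cc2ccc(OCOC)cc2OC)c1O | intermediate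
31 | 5-methoxy-2-[2-methoxy-4-(methoxymethoxy)phenyl]-7-(methoxymethoxy)-8-SC-4H-chromen-4-one | C=C(C)[C@H](CCC(C)(C)O[Si](CC)(CC)CC)Cc1c(OCOC)cc(OC)c2c1OC(c1ccc(OCOC)cc1OC)=CC2=O | intermediate
32 | (2S)-4-[diethoxy(methyl)silyloxy]-5-methoxy-2-[2-methoxy-4-(methoxymethoxy)phenyl]-7-(methoxymethoxy)-8-SC-2H-chromene | C=C(C)[C@H](CCC(C)(C)O[Si](CC)(CC)CC)Cc1c(OCOC)cc(OC)c2c1O[C@H](c1ccc(OCOC)cc1OC)C=C2O[Si](C)(OCC)OCC | intermediate
33 | (2S)-5-methoxy-2-[2-methoxy-4-(methoxymethoxy)phenyl]-7-(methoxymethoxy)-8-SC-2,3-dihydro-4H-chromen-4-one | C=C(C)[C@H](CCC(C)(C)O[Si](CC)(CC)CC)Cc1c(OCOC)cc(OC)c2c1O[C@H](c1ccc(OCOC)cc1OC)CC2=O | intermediate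
34 | (2S)-5-methoxy-2-[2-methoxy-4-(trimethylsilyloxy)phenyl]-8-SC-7-(trimethylsilyloxy)-2,3-dihydro-4H-chromen-4-one | C=C(C)[C@H](CCC(C)(C)O[Si](CC)(CC)CC)Cc1c(O[Si](C)(C)C)cc(OC)c2c1O[C@H](c1ccc(O[Si](C)(C)C)cc1OC)CC2=O | intermediate
35 | (2S)-7-hydroxy-2-(4-hydroxy-2-methoxyphenyl)-8-[(2R)-5-hydroxy-5-methyl-2-(prop-1-en-2-yl)hexyl]-5-methoxy-2,3-dihydro-4H-chromen-4-one | C=C(C)[C@H](CCC(C)(C)O)Cc1c(O)cc(OC)c2c1O[C@H](c1ccc(O)cc1OC)CC2=O | target

Total step count: 17. Longest linear sequence: 12 steps (steps 1–6, 10–12, 15–17).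

**Steps most likely to fail, with fallbacks**

Step 15. The aryne may be consumed by an intramolecular ene reaction with the isopropenyl group before the carboxylate reaches it. The carboxylate may also add at C4a instead of C8a, or the aryl anion may be protonated before the acyl group migrates, leaving only an aryl ester. The fallback avoids the aryne altogether; it sets out from carbamate 18 and acid 28 and comes back at flavone 31. Acid 28 is condensed with N,O-dimethylhydroxylamine hydrochloride (carbodiimide, i-Pr2NEt, CH2Cl2) to the Weinreb amide N-methoxy-3-[2-methoxy-4-(methoxymethoxy)phenyl]-N-methylprop-2-ynamide F1. Carbamate 18 is N-silylated and ortho-lithiated exactly as in step 11 (19, 20), and the aryllithium is acylated with F1 at −78 °C to give, after work-up, the ynone 3-methoxy-2-{3-[2-methoxy-4-(methoxymethoxy)phenyl]prop-2-ynoyl}-5-(methoxymethoxy)-6-SC-phenyl N-(propan-2-yl)carbamate F2. DBU and Et2NH in MeCN at 40 °C then cleave the carbamate, and the amine-mediated 6-endo cyclisation of the freed 2-hydroxyaryl ynone 30 gives 31.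

Step 16. Hydride may be delivered without facial preference. The catalyst may fail to turn over on this electron-rich vinylogous ester with its ortho-substituted ring B, or the C4 carbonyl may be reduced further. The fallback sets out from flavone 31 and comes back at 33. Conjugate reduction with LiBH(s-Bu)3 in THF at −78 °C gives the C2-epimeric mixture 5-methoxy-2-[2-methoxy-4-(methoxymethoxy)phenyl]-7-(methoxymethoxy)-8-SC-2,3-dihydro-4H-chromen-4-one F3. The two diastereomers are separated by preparative HPLC on a chiral stationary phase into 33 and the (2R) epimer of 33 F4. F4 is returned to the mixture with NaOAc in EtOH at 60 °C, which equilibrates C2 through the ring-opened (E)-1-[2-hydroxy-6-methoxy-4-(methoxymethoxy)-3-SC-phenyl]-3-[2-methoxy-4-(methoxymethoxy)phenyl]prop-2-en-1-one F5, and is separated again.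

Step 10. Transmetalation and reductive elimination may be slow at the doubly ortho-substituted aryl iodide, so that the alkylzinc is protonated by the carbamate N–H or the iodide is simply reduced. The fallback is a B-alkyl Suzuki coupling; it sets out from iodide 9 and comes back at 18. Iodide 9 is lithiated with t-BuLi (2 equiv) in Et2O at −78 °C and trapped with B-methoxy-9-borabicyclo[3.3.1]nonane to give lithium 9-methoxy-9-[(2S)-5-methyl-2-(prop-1-en-2-yl)-5-(triethylsilyloxy)hexyl]-9-boranuidabicyclo[3.3.1]nonane F6. F6 is coupled directly with 16 (Pd(dppf)Cl2, aq. K3PO4, DMF, rt) to give 18.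

**Further compounds**

F1 | step 15 | N-methoxy-3-[2-methoxy-4-(methoxymethoxy)phenyl]-N-methylprop-2-ynamide | COCOc1ccc(C#CC(=O)N(C)OC)c(OC)c1
F2 | step 15 | 3-methoxy-2-{3-[2-methoxy-4-(methoxymethoxy)phenyl]prop-2-ynoyl}-5-(methoxymethoxy)-6-SC-phenyl N-(propan-2-yl)carbamate | C=C(C)[C@H](CCC(C)(C)O[Si](CC)(CC)CC)Cc1c(OCOC)cc(OC)c(C(=O)C#Cc2ccc(OCOC)cc2OC)c1OC(=O)NC(C)C
F3 | step 16 | C2-epimeric mixture of 5-methoxy-2-[2-methoxy-4-(methoxymethoxy)phenyl]-7-(methoxymethoxy)-8-SC-2,3-dihydro-4H-chromen-4-one | C=C(C)[C@H](CCC(C)(C)O[Si](CC)(CC)CC)Cc1c(OCOC)cc(OC)c2c1OC(c1ccc(OCOC)cc1OC)CC2=O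
F4 | step 16 | (2R)-5-methoxy-2-[2-methoxy-4-(methoxymethoxy)phenyl]-7-(methoxymethoxy)-8-SC-2,3-dihydro-4H-chromen-4-one | C=C(C)[C@H](CCC(C)(C)O[Si](CC)(CC)CC)Cc1c(OCOC)cc(OC)c2c1O[C@@H](c1ccc(OCOC)cc1OC)CC2=O
F5 | step 16 | (E)-1-[2-hydroxy-6-methoxy-4-(methoxymethoxy)-3-SC-phenyl]-3-[2-methoxy-4-(methoxymethoxy)phenyl]prop-2-en-1-one | C=C(C)[C@H](CCC(C)(C)O[Si](CC)(CC)CC)Cc1c(OCOC)cc(OC)c(C(=O)/C=C/c2ccc(OCOC)cc2OC)c1O
F6 | step 10 | lithium 9-methoxy-9-[(2S)-5-methyl-2-(prop-1-en-2-yl)-5-(triethylsilyloxy)hexyl]-9-boranuidabicyclo[3.3.1]nonane | C=C(C)[C@H](CCC(C)(C)O[Si](CC)(CC)CC)C[B-]1(OC)C2CCCC1CCC2.[Li+]
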